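## Structural features

The target is a branched tetraflavanoid. A (+)-catechin core (unit 3) carries a fisetinidol-type unit (7,3',4'-trihydroxyflavan-3-ol) through C4 at C6 (unit 2) and another at C8 (unit 4), and unit 2 carries a third (unit 1) at its own C6. Each unit is a pyran ring C fused to ring A, with a catechol ring B on C2. There are eleven stereocentres. Units 1, 2 and 4 have contiguous all-trans C2–C3–C4 triads (2R,3S, aryl at C4 α; C4 is R in unit 1 and S in units 2 and 4 by CIP), and unit 3 is 2R,3S. The seventeen free hydroxyls, eight of them in four catechols, make the final compound sensitive to air and base, and the C4–aryl bonds are labile to acid. The real difficulties are the regiochemistry of the three aryl–C4 bonds (C6 against C8 of unit 3, C6 of unit 2) and the three C4 configurations. The key step exploits that in units 1, 2 and 4 the O1–C2 bond is a benzylic ether para to the 4'-hydroxyl of ring B. C2 can therefore be the exocyclic carbon of a para-quinone methide, and ring B–C2–C3–C4 is then the carbon chain of a 3-aryl-2-hydroxypropanoic acid with C3 as its carbinol carbon.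

## Logic of the disconnections

39 to 38: the fourteen O–benzyl bonds are cut last. Every hydroxyl that stays masked through the key step carries the same group, so a single hydrogenolysis finishes the route and the oxidisable polyphenol exists only at the end. The forward step must leave the O1–C2 ring ethers and the C4–aryl bonds intact.

38 to 36: the three O1–C2 bonds of units 1, 2 and 4 are cut. Three rings and three stereocentres disappear, and 36 is an open chain whose remaining stereocentres sit in 1,2-pairs. The forward step must oxidise only the three 4-hydroxy-3-benzyloxybenzyl groups and must end 2,3-trans in each ring.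

36 to 33: the C4–H bonds of units 2 and 4 and the six O–allyl bonds are cut. C4 is set by hydride addition to an ortho-quinone methide of ring A, so its configuration derives from C3 and the ring A phenols are freed in the same operation. The forward step needs a deallylation that spares benzyl ethers and a face-selective hydride addition.

33 to 29 and 31: the bond from C4 of unit 4 to C8 of unit 3 is cut. It forms by adding a C8 aryllithium to a ketone, which fixes the regiochemistry through the bromine at C8 of 29.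

29 to 27 and 18: the bond from C4 of unit 2 to C6 of unit 3 is cut. Iodine at C6 of 18 exchanges before bromine at C8, so C6 is addressed first without protecting C8.

27 to 25 and 8; 31 to 11 and 8; 20 to 13 and 8: the aryl–carbonyl bonds are cut. One chiral chain, 8, serves all three units, and each ketone forms by a single acylation of an aryllithium.

25 to 24, and 24 to 20 and 10: the O–allyl bond, then the C4–C4a bond and the C4–H bond of unit 1 are cut. The ring A phenol of unit 1 enters unprotected from 10, so that only this ring can become quinoid while ring A of unit 2 stays allylated. This is needed because the two aryl groups on C4 of unit 1 are otherwise nearly alike.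

8 to 7, 6, then 3 and 4; 3 to 2 and 1: the C2–ring B bond is cut at an epoxide carbon. The stereocentre comes unchanged from 4, and the 3'-benzyl/4'-allyl pattern is fixed on 1 before the chain exists. The forward step needs a regioselective bromination of 1 and a regioselective epoxide opening.

13 to 12, 10 and 9; 11 to 10: the carbon–halogen and O–allyl bonds of the ring A blocks are cut. Halogens are placed while the phenol directs and before any alkene is present.

18 to 17, 16 and 14: the two carbon–halogen bonds and the five O–benzyl bonds of unit 3 are cut, which leads back to the natural flavan-3-ol with both of its stereocentres in place.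

## Other disconnections considered

Alternative 1: The cut runs through O1–C2 and C3–O of ring C in unit 2 and leads back to A2, a ring-contracted 2,3-dihydrobenzofuran in which the ring oxygen sits on the future C3 and the future C2 is an exocyclic benzylic mesylate. In the forward step Zn(OAc)2 would assist loss of mesylate with participation of the furan oxygen, and acetate would open the bridged oxonium ion at the old furan C2 to give A1.
- In its favour: both new centres arise by inversion, so the outcome does not rest on an equilibrium. This is better than the chosen plan wherever the thermodynamic preference at C2 is small.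
- In its favour: C4 is set in a five-membered ring where trans is strongly preferred, which is equal to or better than the open-chain hydride addition used here.
- Equal: A1 carries bromine at C6 of unit 2 and C8 of unit 3, the same regiochemical handles as in the chosen plan.
- Against it: the mesylate is para to a benzyloxy group, so unassisted ionisation should compete with oxygen participation and erode the stereospecificity.
- Against it: one ring is made per operation, A2 is itself a long target, and the acetate needs separate handling. On step economy the chosen plan, which closes three rings at once, is ahead.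

Alternative 2: The cut runs through O1–C2 and C3–C4 of ring C in unit 4. In the forward step the carbinol A4 would lose water under a chiral phosphoric acid to an ortho-quinone methide, which would add the E-styrylsilane A5 in a [4+2] manner to give A3.
- In its favour: two skeletal bonds, one of them C–C, and three stereocentres form in one step from an achiral alkene. This is better than the chosen plan on bonds per step and on fragment simplicity, and no chiral chain is needed.
- Equal: both plans pass through acid- or base-sensitive quinone methides.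
- Against it: silicon must later become the C3 hydroxyl by Tamao–Fleming oxidation on a crowded carbon beside many electron-rich rings.
- Against it: the 3,4-trans relation depends on exo/endo control, the catalyst must match the catechin centres, and a vinylsilane is a weak 2π partner.
- Against it: each unit needs its own cycloaddition, so the overall step count should exceed that of the chosen plan.

Alternative 3: The cut is C3–C4 of ring C in unit 4. In the forward step Bu4NF would activate the diarylmethyl trimethylsilane of A7 and the benzylic carbanion equivalent would add to the tethered α-aryloxy aldehyde to give A6.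
- In its favour: no oxidant is used, which is better than the chosen plan with regard to oxidisable phenols.
- In its favour: the C3 hydroxyl arrives free and differentiated. This is better if unit 4 needed separate 3-O chemistry and equal here.
- Against it: C2 of A7 is benzylic, oxygenated and α to the aldehyde, so basic fluoride should epimerise it.
- Against it: an electron-rich diarylmethylsilane releases its carbanion reluctantly, so protodesilylation is likely.
- Against it: C3 and C4 form under kinetic, reversible aldol control, whereas the chosen plan forms only C–O bonds under thermodynamic control with C3 and C4 already fixed.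
- Against it: one ring forms per run, so step economy is again lower.

Key step: step 21

Remark: the commercial acid with a free catechol offers no way to benzylate O-3' alone, so its skeleton (ring B–C2–C3–C4) is built from methyl (R)-glycidate and an aryl bromide already carrying 3-O-benzyl/4-O-allyl; a check of 36, 38 and 39 against one another (ring sizes, fourteen benzyl ethers, every configuration) showed nothing to correct.

Step 1
Reactants: 1 2-(benzyloxy)phenol
Product: 2 2-(benzyloxy)-4-bromophenol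
Conditions: NBS (1.0 equiv), MeCN, 0 °C
Reagents that add atoms: N-bromosuccinimide, BrN1C(=O)CCC1=O
Why: Electrophilic aromatic bromination; the free hydroxyl is the stronger director and its para position is open, so bromine should enter para to OH, which fixes the later 4'-OH/3'-OBn pattern of ring B.

Step 2
Reactants: 2 2-(benzyloxy)-4-bromophenol
Product: 3 1-(allyloxy)-2-(benzyloxy)-4-bromobenzene
Conditions: allyl bromide, K2CO3, DMF, rt
Reagents that add atoms: allyl bromide, C=CCBr
Why: Williamson etherification; allyl is the single temporary group of the route, stable to organolithiums at −78 °C and removable by zerovalent palladium beside benzyl ethers.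

Step 3
Reactants: 3 1-(allyloxy)-2-(benzyloxy)-4-bromobenzene; 4 methyl (2R)-oxirane-2-carboxylate (methyl (R)-glycidate)
Product: 6 methyl (2R)-3-[4-(allyloxy)-3-(benzyloxy)phenyl]-2-hydroxypropanoate, via aryl Grignard reagent 5 (not isolated)
Conditions: Mg, THF, 40 °C; then CuI (10 mol%), 4, THF, −40 → −20 °C; aq NH4Cl
Reagents that add atoms: none
Why: Copper-catalysed Grignard opening of a terminal epoxide at its unsubstituted carbon (SN2), a known reaction of glycidic esters; no bond at the stereocentre is touched, so the (R) carbinol of 4 becomes C3 of the flavan chain, and the low temperature should keep the ester and the allyl ether out of reach.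

Step 4
Reactants: 6 methyl (2R)-3-[4-(allyloxy)-3-(benzyloxy)phenyl]-2-hydroxypropanoate
Product: 7 methyl (2R)-3-[4-(allyloxy)-3-(benzyloxy)phenyl]-2-(benzyloxy)propanoate
Conditions: BnBr, Ag2O, Bu4NI (cat.), CH2Cl2, rt, dark
Reagents that add atoms: benzyl bromide, BrCc1ccccc1
Why: Silver-oxide-mediated O-alkylation (Purdie-type) needs no strong base, so the stereocentre α to the ester should not epimerise.

Step 5
Reactants: 7 methyl (2R)-3-[4-(allyloxy)-3-(benzyloxy)phenyl]-2-(benzyloxy)propanoate
Product: 8 (2R)-3-[4-(allyloxy)-3-(benzyloxy)phenyl]-2-(benzyloxy)-N-methoxy-N-methylpropanamide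
Conditions: MeNHOMe·HCl, i-PrMgCl, THF, −20 → 0 °C
Reagents that add atoms: N,O-dimethylhydroxylamine hydrochloride, CNOC.Cl
Why: Weinreb amide formation by aminolysis of the ester with the chloromagnesium amide; the amide later accepts exactly one aryllithium through its chelated tetrahedral adduct.

Step 6
Reactants: 9 4-bromobenzene-1,3-diol (4-bromoresorcinol)
Product: 10 5-(benzyloxy)-2-bromophenol
Conditions: BnBr (1.0 equiv), K2CO3, acetone, reflux
Reagents that add atoms: benzyl bromide, BrCc1ccccc1
Why: Williamson monoalkylation; the hydroxyl para to bromine is unhindered, so one equivalent of benzyl bromide should alkylate it in preference and leave the hydroxyl next to bromine, which becomes O1.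

Step 7
Reactants: 10 5-(benzyloxy)-2-bromophenol
Product: 11 2-(allyloxy)-4-(benzyloxy)-1-bromobenzene
Conditions: allyl bromide, K2CO3, DMF, rt
Reagents that add atoms: allyl bromide, C=CCBr
Why: Williamson etherification masks the future O1 of unit 4 as an allyl ether next to the bromine that is later exchanged for lithium.

Step 8
Reactants: 10 5-(benzyloxy)-2-bromophenol
Product: 12 5-(benzyloxy)-2-bromo-4-iodophenol
Conditions: NIS (1.05 equiv), MeCN, 0 °C → rt
Reagents that add atoms: N-iodosuccinimide, IN1C(=O)CCC1=O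
Why: Electrophilic aromatic iodination para to the free phenol and ortho to the benzyloxy group, the most activated open position; the iodide gives a site that exchanges with n-BuLi before the bromide.

Step 9
Reactants: 12 5-(benzyloxy)-2-bromo-4-iodophenol
Product: 13 1-(allyloxy)-5-(benzyloxy)-2-bromo-4-iodobenzene
Conditions: allyl bromide, K2CO3, DMF, rt
Reagents that add atoms: allyl bromide, C=CCBr
Why: Williamson etherification, placed after the iodination so that the iodonium source never meets the allyl double bond.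

Step 10
Reactants: 14 (+)-catechin
Product: 16 3,5,7,3',4'-penta-O-benzyl-(+)-catechin, via 5,7,3',4'-tetra-O-benzylcatechin 15 (not isolated)
Conditions: BnBr, K2CO3, DMF, rt; then NaH, 0 °C → rt
Reagents that add atoms: benzyl bromide, BrCc1ccccc1
Why: Two-stage Williamson benzylation in one flask; carbonate alkylates the four phenols first, which avoids C-benzylation and base-induced epimerisation at C2, and NaH then benzylates the secondary alcohol.

Step 11
Reactants: 16 3,5,7,3',4'-penta-O-benzyl-(+)-catechin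
Product: 17 8-bromo-3,5,7,3',4'-penta-O-benzylcatechin
Conditions: NBS (1.0 equiv), CH2Cl2, −78 → 0 °C
Reagents that add atoms: N-bromosuccinimide, BrN1C(=O)CCC1=O
Why: Electrophilic bromination of the phloroglucinol-type ring A; C8 is the more nucleophilic and less hindered position of 5,7-di-O-benzylflavans, a well-established regioselectivity.

Step 12
Reactants: 17 8-bromo-3,5,7,3',4'-penta-O-benzylcatechin
Product: 18 8-bromo-6-iodo-3,5,7,3',4'-penta-O-benzylcatechin
Conditions: NIS (1.2 equiv), CF3CO2H (cat.), CH2Cl2, 0 °C → rt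
Reagents that add atoms: N-iodosuccinimide, IN1C(=O)CCC1=O
Why: Second electrophilic halogenation at the only open ring A position (C6); iodine at C6 and bromine at C8 allow two successive site-defined halogen–lithium exchanges.

Step 13
Reactants: 13 1-(allyloxy)-5-(benzyloxy)-2-bromo-4-iodobenzene; 8 (2R)-3-[4-(allyloxy)-3-(benzyloxy)phenyl]-2-(benzyloxy)-N-methoxy-N-methylpropanamide
Product: 20 (2R)-1-[4-(allyloxy)-2-(benzyloxy)-5-bromophenyl]-3-[4-(allyloxy)-3-(benzyloxy)phenyl]-2-(benzyloxy)propan-1-one, via aryllithium 19 (not isolated)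
Conditions: n-BuLi (1.0 equiv), THF, −78 °C; then 8, −78 → −40 °C; aq NH4Cl
Reagents that add atoms: none
Why: Iodine–lithium exchange is much faster than bromine–lithium exchange at −78 °C, and the aryllithium acylates the Weinreb amide once; this forms the bond from C4 of unit 1 to C6 of ring A of unit 2 and keeps the bromine for step 16.

Step 14
Reactants: 10 5-(benzyloxy)-2-bromophenol; 20 (2R)-1-[4-(allyloxy)-2-(benzyloxy)-5-bromophenyl]-3-[4-(allyloxy)-3-(benzyloxy)phenyl]-2-(benzyloxy)propan-1-one
Product: 24 2-[(1S,2R)-1-[4-(allyloxy)-2-(benzyloxy)-5-bromophenyl]-3-[4-(allyloxy)-3-(benzyloxy)phenyl]-2-(benzyloxy)propyl]-5-(benzyloxy)phenol, via lithium 5-(benzyloxy)-2-lithiophenolate 21 (not isolated), via tertiary carbinol 22 (not isolated), via ortho-quinone methide 23 (not isolated)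
Conditions: 10, n-BuLi (2.0 equiv), THF, −78 → −20 °C; 20, −78 → 0 °C; then EtOH, NaBH4, 2 M aq NaOH, 50 °C
Reagents that add atoms: none
Why: The ortho-lithiated phenolate adds to the ketone, the 2-hydroxyaryl carbinol loses hydroxide from its phenolate to give 23, and borohydride adds 1,4 (the known NaBH4 hydrogenolysis of ortho-hydroxybenzylic alcohols in alkali). C4 of unit 1 is set here: allylic 1,3-strain holds H3 in the plane of the exocyclic C4=C4a bond and hydride should enter anti to the C3–OBn bond (Felkin–Anh-type addition to a γ-alkoxy acceptor), which gives (1S,2R). Only ring A of unit 1 has a free hydroxyl, so only this ring can become quinoid although the two aryl groups on C4 are otherwise alike.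

Step 15
Reactants: 24 2-[(1S,2R)-1-[4-(allyloxy)-2-(benzyloxy)-5-bromophenyl]-3-[4-(allyloxy)-3-(benzyloxy)phenyl]-2-(benzyloxy)propyl]-5-(benzyloxy)phenol
Product: 25 1-(allyloxy)-5-(benzyloxy)-2-[(1S,2R)-1-[4-(allyloxy)-2-(benzyloxy)-5-bromophenyl]-3-[4-(allyloxy)-3-(benzyloxy)phenyl]-2-(benzyloxy)propyl]benzene
Conditions: allyl bromide, K2CO3, DMF, 40 °C
Reagents that add atoms: allyl bromide, C=CCBr
Why: Williamson etherification re-masks the ring A phenol of unit 1 so that the following organolithium steps meet no acidic proton.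

Step 16
Reactants: 25 1-(allyloxy)-5-(benzyloxy)-2-[(1S,2R)-1-[4-(allyloxy)-2-(benzyloxy)-5-bromophenyl]-3-[4-(allyloxy)-3-(benzyloxy)phenyl]-2-(benzyloxy)propyl]benzene; 8 (2R)-3-[4-(allyloxy)-3-(benzyloxy)phenyl]-2-(benzyloxy)-N-methoxy-N-methylpropanamide
Product: 27 (2R)-1-{2-(allyloxy)-4-(benzyloxy)-5-[(1S,2R)-1-[2-(allyloxy)-4-(benzyloxy)phenyl]-3-[4-(allyloxy)-3-(benzyloxy)phenyl]-2-(benzyloxy)propyl]phenyl}-3-[4-(allyloxy)-3-(benzyloxy)phenyl]-2-(benzyloxy)propan-1-one, via aryllithium 26 (not isolated)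
Conditions: n-BuLi (1.05 equiv), THF, −78 °C; then 8, −78 → −40 °C; aq NH4Cl
Reagents that add atoms: none
Why: Bromine–lithium exchange next to the allyloxy group (the ortho-allyloxy aryllithium is stable at −78 °C) followed by Weinreb acylation forms the C4–C4a bond of unit 2; the diarylmethine C–H is not acidic enough to interfere.

Step 17
Reactants: 18 8-bromo-6-iodo-3,5,7,3',4'-penta-O-benzylcatechin; 27 (2R)-1-{2-(allyloxy)-4-(benzyloxy)-5-[(1S,2R)-1-[2-(allyloxy)-4-(benzyloxy)phenyl]-3-[4-(allyloxy)-3-(benzyloxy)phenyl]-2-(benzyloxy)propyl]phenyl}-3-[4-(allyloxy)-3-(benzyloxy)phenyl]-2-(benzyloxy)propan-1-one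
Product: 29 tertiary alcohol formed by 1,2-addition of 28 to the carbonyl group of 27 (C4 of unit 2 bonded to C6 of unit 3; both carbinol epimers; C8 bromine kept), via 8-bromo-6-lithio-penta-O-benzylcatechin 28 (not isolated)
Conditions: 18 (1.5 equiv), n-BuLi (1.5 equiv), THF, −78 °C; CeCl3, −78 °C; then 27, −78 → −30 °C; aq NH4Cl
Reagents that add atoms: none
Why: Selective iodine–lithium exchange at C6 and 1,2-addition of the derived organocerium reagent, which suppresses enolisation of the α-benzyloxy ketone, form the bond from C4 of unit 2 to C6 of unit 3, in analogy to aryllithium additions to chroman-4-ones used for 4-arylflavans. Both carbinol epimers are carried on because C4 becomes planar again in step 20.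

Step 18
Reactants: 11 2-(allyloxy)-4-(benzyloxy)-1-bromobenzene; 8 (2R)-3-[4-(allyloxy)-3-(benzyloxy)phenyl]-2-(benzyloxy)-N-methoxy-N-methylpropanamide
Product: 31 (2R)-1-[2-(allyloxy)-4-(benzyloxy)phenyl]-3-[4-(allyloxy)-3-(benzyloxy)phenyl]-2-(benzyloxy)propan-1-one, via aryllithium 30 (not isolated)
Conditions: n-BuLi (1.0 equiv), THF, −78 °C; then 8, −78 → −40 °C; aq NH4Cl
Reagents that add atoms: none
Why: Bromine–lithium exchange and single Weinreb acylation give the ketone of unit 4 with its C4–C4a bond in place.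

Step 19
Reactants: 29 tertiary alcohol from step 17; 31 (2R)-1-[2-(allyloxy)-4-(benzyloxy)phenyl]-3-[4-(allyloxy)-3-(benzyloxy)phenyl]-2-(benzyloxy)propan-1-one
Product: 33 bis-carbinol formed by 1,2-addition of 32 to the carbonyl group of 31 (C4 of unit 4 bonded to C8 of unit 3; hexa-O-allyl tetradeca-O-benzyl; carbinol epimers), via C8-lithiated lithium alkoxide 32 (not isolated)
Conditions: n-BuLi (2.1 equiv), THF, −78 °C; CeCl3, −78 °C; then 31 (2 equiv), −78 → −30 °C; aq NH4Cl
Reagents that add atoms: none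
Why: The first equivalent of n-BuLi deprotonates the tertiary hydroxyl and the second exchanges the C8 bromine; the organocerium reagent derived from it adds to the small ketone used in excess and forms the bond from C4 of unit 4 to C8 of unit 3.

Step 20
Reactants: 33 bis-carbinol from step 19
Product: 36 tetradeca-O-benzyl open-chain tetramer (C2 methylenes; free ring A phenols and free 4'-hydroxyls in units 1/2/4; each chain 3R and 4S by CIP), via hexaphenol bis-carbinol 34 (not isolated), via bis(ortho-quinone methide) 35 (not isolated)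
Conditions: Pd(PPh3)4 (20 mol%), NaBH4, THF, rt; then EtOH, 2 M aq NaOH, 50 °C, Ar
Reagents that add atoms: none
Why: Zerovalent palladium passes the six allyl groups on to borohydride (the known Pd(PPh3)4/NaBH4 cleavage of aryl allyl ethers, to which benzyl ethers are inert); the two 2-hydroxyaryl carbinols then ionise in warm alkali to ortho-quinone methides of rings A of units 2 and 4 and take up hydride 1,4. As in step 14, H3 eclipses the exocyclic double bond and hydride should add anti to C3–OBn, which gives the (S) C4 centres of both units. The catechin ring carries no free phenol, so the quinoid ring is always ring A of the unit being set.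

Step 21
Reactants: 36 tetradeca-O-benzyl open-chain tetramer from step 20
Product: 38 tetradeca-O-benzyl ether of the target with free 4'-hydroxyls in units 1/2/4 (all three new rings 2,3-trans-3,4-trans), via tris(para-quinone methide) 37 (not isolated)
Conditions: Ag2O (3.3 equiv), CH2Cl2, rt, dark, Ar; filter; Et3N (0.3 equiv), CH2Cl2, rt
Reagents that add atoms: none
Why: Ag2O (monovalent silver, reduced to silver metal) dehydrogenates each 4-hydroxy-3-benzyloxybenzyl group by two one-electron transfers from the phenoxide and loss of the benzylic C2 proton, which gives the para-quinone methide 37 with C2 as its exocyclic carbon. The closest known reaction type is the Ag2O oxidation of 4-alkyl-2-alkoxyphenols to quinone methides with capture by a neighbouring phenol to form a flavan; its reverse is the base-induced C2 epimerisation of flavan-3-ols through the ring-opened quinone methide. Each of the three pyran rings closes in the same mode, a 6-exo-trig oxa-1,6-addition of the ring A hydroxyl to C2 that restores the aromatic ring B and forms O1–C2. Each new stereocentre (C2 of units 1, 2 and 4) is controlled by the two centres already in its ring: the C3 benzyloxy group and the C4 aryl are trans and both equatorial in the half-chair, so a chair-like closure places the C2 aryl equatorial (2,3-trans). Triethylamine can reopen a ring through the same quinone methide, so a kinetic 2,3-cis isomer, which needs either an axial aryl or a ring flip that makes the C3 and C4 groups axial, should drain to the all-equatorial product. The selectivity needed is oxidation of the three guaiacol-type rings only: their ortho-alkoxy groups make them the most easily oxidised phenols, the ring A phenols have only a meta oxygen, and 1.1 equivalents of Ag2O per ring leave no oxidant for them or for the C4 methines. Each quinone methide has its own ring A hydroxyl within reach of a six-membered transition state, so ring closure should outrun addition of any other phenol.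

Step 22
Reactants: 38 tetradeca-O-benzyl ether from step 21
Product: 39 fisetinidol-(4α→6)-fisetinidol-(4α→6)-[fisetinidol-(4α→8)]-catechin (target)
Conditions: H2 (1 atm), Pd(OH)2/C, THF–MeOH, rt
Reagents that add atoms: none
Why: Hydrogenolysis of the fourteen benzyl ethers over palladium; the O1–C2 ring ethers survive such conditions in the debenzylation of protected flavan-3-ol oligomers, and no stereocentre is touched.

## Compound list

1 | 2-(benzyloxy)phenol | Oc1ccccc1OCc1ccccc1 | starting material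
2 | 2-(benzyloxy)-4-bromophenol | Oc1ccc(Br)cc1OCc1ccccc1 | intermediate
3 | 1-(allyloxy)-2-(benzyloxy)-4-bromobenzene | C=CCOc1ccc(Br)cc1OCc1ccccc1 | intermediate
4 | methyl (2R)-oxirane-2-carboxylate | COC(=O)[C@H]1CO1 | starting material
5 | [4-(allyloxy)-3-(benzyloxy)phenyl]magnesium bromide | C=CCOc1ccc([Mg]Br)cc1OCc1ccccc1 | intermediate
6 | methyl (2R)-3-[4-(allyloxy)-3-(benzyloxy)phenyl]-2-hydroxypropanoate | COC(=O)[C@H](O)Cc1ccc(OCC=C)c(OCc2ccccc2)c1 | intermediate
7 | methyl (2R)-3-[4-(allyloxy)-3-(benzyloxy)phenyl]-2-(benzyloxy)propanoate | COC(=O)[C@H](OCc1ccccc1)Cc1ccc(OCC=C)c(OCc2ccccc2)c1 | intermediate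
8 | (2R)-3-[4-(allyloxy)-3-(benzyloxy)phenyl]-2-(benzyloxy)-N-methoxy-N-methylpropanamide | CON(C)C(=O)[C@H](OCc1ccccc1)Cc1ccc(OCC=C)c(OCc2ccccc2)c1 | intermediate
9 | 4-bromobenzene-1,3-diol | Oc1ccc(Br)c(O)c1 | starting material
10 | 5-(benzyloxy)-2-bromophenol | Oc1cc(OCc2ccccc2)ccc1Br | intermediate
11 | 2-(allyloxy)-4-(benzyloxy)-1-bromobenzene | C=CCOc1cc(OCc2ccccc2)ccc1Br | intermediate
12 | 5-(benzyloxy)-2-bromo-4-iodophenol | Oc1cc(OCc2ccccc2)c(I)cc1Br | intermediate
13 | 1-(allyloxy)-5-(benzyloxy)-2-bromo-4-iodobenzene | C=CCOc1cc(OCc2ccccc2)c(I)cc1Br | intermediate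
14 | (+)-catechin, (2R,3S) | Oc1cc(O)c2c(c1)O[C@H](c1ccc(O)c(O)c1)[C@@H](O)C2 | starting material
15 | 5,7,3',4'-tetra-O-benzyl-(+)-catechin | c1ccccc1COc1cc(OCc3ccccc3)c2c(c1)O[C@H](c1ccc(OCc3ccccc3)c(OCc3ccccc3)c1)[C@@H](O)C2 | intermediate
16 | 3,5,7,3',4'-penta-O-benzyl-(+)-catechin | c1ccccc1COc1cc(OCc3ccccc3)c2c(c1)O[C@H](c1ccc(OCc3ccccc3)c(OCc3ccccc3)c1)[C@@H](OCc1ccccc1)C2 | intermediate
17 | 8-bromo-3,5,7,3',4'-penta-O-benzylcatechin | c1ccccc1COc1cc(OCc3ccccc3)c2c(c1Br)O[C@H](c1ccc(OCc3ccccc3)c(OCc3ccccc3)c1)[C@@H](OCc1ccccc1)C2 | intermediate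
18 | 8-bromo-6-iodo-3,5,7,3',4'-penta-O-benzylcatechin | c1ccccc1COc1c(I)c(OCc3ccccc3)c2c(c1Br)O[C@H](c1ccc(OCc3ccccc3)c(OCc3ccccc3)c1)[C@@H](OCc1ccccc1)C2 | intermediate
19 | [4-(allyloxy)-2-(benzyloxy)-5-bromophenyl]lithium | C=CCOc1cc(OCc2ccccc2)c([Li])cc1Br | intermediate
20 | (2R)-1-[4-(allyloxy)-2-(benzyloxy)-5-bromophenyl]-3-[4-(allyloxy)-3-(benzyloxy)phenyl]-2-(benzyloxy)propan-1-one | C=CCOc1ccc(cc1OCc5ccccc5)C[C@@H](OCc5ccccc5)C(=O)c1c(OCc5ccccc5)cc(OCC=C)c(Br)c1 | intermediate
21 | lithium 5-(benzyloxy)-2-lithiophenolate | [Li]Oc1cc(OCc2ccccc2)ccc1[Li] | intermediate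
22 | 2-[(2R)-1-[4-(allyloxy)-2-(benzyloxy)-5-bromophenyl]-3-[4-(allyloxy)-3-(benzyloxy)phenyl]-2-(benzyloxy)-1-hydroxypropyl]-5-(benzyloxy)phenol (C1 epimers; formed as its dilithium salt) | C=CCOc1ccc(cc1OCc5ccccc5)C[C@@H](OCc5ccccc5)C(O)(c1ccc(OCc5ccccc5)cc1O)c1c(OCc5ccccc5)cc(OCC=C)c(Br)c1 | intermediate
23 | 6-[(2R)-1-[4-(allyloxy)-2-(benzyloxy)-5-bromophenyl]-3-[4-(allyloxy)-3-(benzyloxy)phenyl]-2-(benzyloxy)propylidene]-3-(benzyloxy)cyclohexa-2,4-dien-1-one | C=CCOc1ccc(cc1OCc5ccccc5)C[C@@H](OCc5ccccc5)C(=C1C=CC(OCc5ccccc5)=CC1=O)c1c(OCc5ccccc5)cc(OCC=C)c(Br)c1 | intermediate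
24 | 2-[(1S,2R)-1-[4-(allyloxy)-2-(benzyloxy)-5-bromophenyl]-3-[4-(allyloxy)-3-(benzyloxy)phenyl]-2-(benzyloxy)propyl]-5-(benzyloxy)phenol | C=CCOc1ccc(cc1OCc5ccccc5)C[C@@H](OCc5ccccc5)[C@@H](c1ccc(OCc5ccccc5)cc1O)c1c(OCc5ccccc5)cc(OCC=C)c(Br)c1 | intermediate
25 | 1-(allyloxy)-5-(benzyloxy)-2-[(1S,2R)-1-[4-(allyloxy)-2-(benzyloxy)-5-bromophenyl]-3-[4-(allyloxy)-3-(benzyloxy)phenyl]-2-(benzyloxy)propyl]benzene | C=CCOc1ccc(cc1OCc5ccccc5)C[C@@H](OCc5ccccc5)[C@@H](c1ccc(OCc5ccccc5)cc1OCC=C)c1c(OCc5ccccc5)cc(OCC=C)c(Br)c1 | intermediate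
26 | aryllithium of 25 (lithium in place of bromine) | C=CCOc1ccc(cc1OCc5ccccc5)C[C@@H](OCc5ccccc5)[C@@H](c1ccc(OCc5ccccc5)cc1OCC=C)c1c(OCc5ccccc5)cc(OCC=C)c([Li])c1 | intermediate
27 | (2R)-1-{2-(allyloxy)-4-(benzyloxy)-5-[(1S,2R)-1-[2-(allyloxy)-4-(benzyloxy)phenyl]-3-[4-(allyloxy)-3-(benzyloxy)phenyl]-2-(benzyloxy)propyl]phenyl}-3-[4-(allyloxy)-3-(benzyloxy)phenyl]-2-(benzyloxy)propan-1-one | C=CCOc1ccc(cc1OCc5ccccc5)C[C@@H](OCc5ccccc5)[C@@H](c1ccc(OCc5ccccc5)cc1OCC=C)c1c(OCc5ccccc5)cc(OCC=C)c(c1)C(=O)[C@H](OCc5ccccc5)Cc1ccc(OCC=C)c(OCc5ccccc5)c1 | intermediate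
28 | 8-bromo-6-lithio-3,5,7,3',4'-penta-O-benzylcatechin | c1ccccc1COc1c([Li])c(OCc3ccccc3)c2c(c1Br)O[C@H](c1ccc(OCc3ccccc3)c(OCc3ccccc3)c1)[C@@H](OCc1ccccc1)C2 | intermediate
29 | tertiary alcohol from 28 and the carbonyl of 27 (unit 2 carbinol on C6 of 8-bromo-penta-O-benzylcatechin; carbinol epimers) | C=CCOc1ccc(cc1OCc5ccccc5)C[C@@H](OCc5ccccc5)[C@@H](c1ccc(OCc5ccccc5)cc1OCC=C)c1c(OCc5ccccc5)cc(OCC=C)c(c1)C(O)([C@H](OCc5ccccc5)Cc1ccc(OCC=C)c(OCc5ccccc5)c1)c1c(OCc5ccccc5)c2c(c(Br)c1OCc5ccccc5)O[C@H](c1ccc(OCc5ccccc5)c(OCc5ccccc5)c1)[C@@H](OCc5ccccc5)C2 | intermediate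
30 | [2-(allyloxy)-4-(benzyloxy)phenyl]lithium | C=CCOc1cc(OCc2ccccc2)ccc1[Li] | intermediate
31 | (2R)-1-[2-(allyloxy)-4-(benzyloxy)phenyl]-3-[4-(allyloxy)-3-(benzyloxy)phenyl]-2-(benzyloxy)propan-1-one | C=CCOc1cc(OCc2ccccc2)ccc1C(=O)[C@H](OCc1ccccc1)Cc1ccc(OCC=C)c(OCc2ccccc2)c1 | intermediate
32 | lithium alkoxide of 29 with lithium in place of the C8 bromine | C=CCOc1ccc(cc1OCc5ccccc5)C[C@@H](OCc5ccccc5)[C@@H](c1ccc(OCc5ccccc5)cc1OCC=C)c1c(OCc5ccccc5)cc(OCC=C)c(c1)C(O[Li])([C@H](OCc5ccccc5)Cc1ccc(OCC=C)c(OCc5ccccc5)c1)c1c(OCc5ccccc5)c2c(c([Li])c1OCc5ccccc5)O[C@H](c1ccc(OCc5ccccc5)c(OCc5ccccc5)c1)[C@@H](OCc5ccccc5)C2 | intermediate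
33 | hexa-O-allyl tetradeca-O-benzyl bis-carbinol (C(OH) at C4 of units 2 and 4; carbinol epimers) | C=CCOc1ccc(cc1OCc5ccccc5)C[C@@H](OCc5ccccc5)[C@@H](c1ccc(OCc5ccccc5)cc1OCC=C)c1c(OCc5ccccc5)cc(OCC=C)c(c1)C(O)([C@H](OCc5ccccc5)Cc1ccc(OCC=C)c(OCc5ccccc5)c1)c1c(OCc5ccccc5)c2c(c(C(O)(c3ccc(OCc5ccccc5)cc3OCC=C)[C@H](OCc5ccccc5)Cc3ccc(OCC=C)c(OCc5ccccc5)c3)c1OCc5ccccc5)O[C@H](c1ccc(OCc5ccccc5)c(OCc5ccccc5)c1)[C@@H](OCc5ccccc5)C2 | intermediate
34 | hexaphenol bis-carbinol (33 without its six allyl groups) | Oc1ccc(cc1OCc5ccccc5)C[C@@H](OCc5ccccc5)[C@@H](c1ccc(OCc5ccccc5)cc1O)c1c(OCc5ccccc5)cc(O)c(c1)C(O)([C@H](OCc5ccccc5)Cc1ccc(O)c(OCc5ccccc5)c1)c1c(OCc5ccccc5)c2c(c(C(O)(c3ccc(OCc5ccccc5)cc3O)[C@H](OCc5ccccc5)Cc3ccc(O)c(OCc5ccccc5)c3)c1OCc5ccccc5)O[C@H](c1ccc(OCc5ccccc5)c(OCc5ccccc5)c1)[C@@H](OCc5ccccc5)C2 | intermediate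
35 | bis(ortho-quinone methide) from 34 (rings A of units 2 and 4 quinoid, C4 exocyclic; the two sites may react in turn) | Oc1ccc(cc1OCc5ccccc5)C[C@@H](OCc5ccccc5)[C@@H](c1ccc(OCc5ccccc5)cc1O)C1=CC(=C([C@H](OCc5ccccc5)Cc3ccc(O)c(OCc5ccccc5)c3)c3c(OCc5ccccc5)c2c(c(C(=C4C=CC(OCc5ccccc5)=CC4=O)[C@H](OCc5ccccc5)Cc4ccc(O)c(OCc5ccccc5)c4)c3OCc5ccccc5)O[C@H](c3ccc(OCc5ccccc5)c(OCc5ccccc5)c3)[C@@H](OCc5ccccc5)C2)C(=O)C=C1OCc5ccccc5 | intermediate
36 | tetradeca-O-benzyl open-chain tetramer with C2 methylenes, free ring A phenols and free 4'-hydroxyls in units 1, 2 and 4 | Oc1ccc(cc1OCc5ccccc5)C[C@@H](OCc5ccccc5)[C@@H](c1ccc(OCc5ccccc5)cc1O)c1c(OCc5ccccc5)cc(O)c(c1)[C@H]([C@H](OCc5ccccc5)Cc1ccc(O)c(OCc5ccccc5)c1)c1c(OCc5ccccc5)c2c(c([C@H](c3ccc(OCc5ccccc5)cc3O)[C@H](OCc5ccccc5)Cc3ccc(O)c(OCc5ccccc5)c3)c1OCc5ccccc5)O[C@H](c1ccc(OCc5ccccc5)c(OCc5ccccc5)c1)[C@@H](OCc5ccccc5)C2 | intermediate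
37 | tris(para-quinone methide) from 36 (rings B of units 1, 2 and 4 quinoid, C2 exocyclic) | O=C1C=CC(C=C1OCc5ccccc5)=C[C@@H](OCc5ccccc5)[C@@H](c1ccc(OCc5ccccc5)cc1O)c1c(OCc5ccccc5)cc(O)c(c1)[C@H]([C@H](OCc5ccccc5)C=C1C=CC(=O)C(OCc5ccccc5)=C1)c1c(OCc5ccccc5)c2c(c([C@H](c3ccc(OCc5ccccc5)cc3O)[C@H](OCc5ccccc5)C=C3C=CC(=O)C(OCc5ccccc5)=C3)c1OCc5ccccc5)O[C@H](c1ccc(OCc5ccccc5)c(OCc5ccccc5)c1)[C@@H](OCc5ccccc5)C2 | intermediate
38 | tetradeca-O-benzyl ether of the target with free 4'-hydroxyls in units 1, 2 and 4 | c5ccccc5COc1ccc2c(c1)O[C@H](c1ccc(O)c(OCc5ccccc5)c1)[C@@H](OCc5ccccc5)[C@@H]2c1cc2c(cc1OCc5ccccc5)O[C@H](c1ccc(O)c(OCc5ccccc5)c1)[C@@H](OCc5ccccc5)[C@@H]2c1c(OCc5ccccc5)c2c(c([C@@H]3c4ccc(OCc5ccccc5)cc4O[C@H](c4ccc(O)c(OCc5ccccc5)c4)[C@H]3OCc5ccccc5)c1OCc5ccccc5)O[C@H](c1ccc(OCc5ccccc5)c(OCc5ccccc5)c1)[C@@H](OCc5ccccc5)C2 | intermediate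
39 | fisetinidol-(4α→6)-fisetinidol-(4α→6)-[fisetinidol-(4α→8)]-catechin | Oc1ccc2c(c1)O[C@H](c1ccc(O)c(O)c1)[C@@H](O)[C@@H]2c1cc2c(cc1O)O[C@H](c1ccc(O)c(O)c1)[C@@H](O)[C@@H]2c1c(O)c2c(c([C@@H]3c4ccc(O)cc4O[C@H](c4ccc(O)c(O)c4)[C@H]3O)c1O)O[C@H](c1ccc(O)c(O)c1)[C@@H](O)C2 | target

## Step count and least certain steps

Total step count: 22. Longest linear sequence: 14 steps (1, 2, 3, 4, 5, 13, 14, 15, 16, 17, 19, 20, 21, 22).

Step 21 (key step). The most likely failures are three:
- renewed oxidation of rings that have already closed, since their 4'-hydroxy-3'-benzyloxyphenyl groups remain oxidisable at C2;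
- tautomerisation of a quinone methide to the 4-hydroxystyryl enol ether, which would destroy C3;
- incomplete closure leaving mixtures of partly cyclised material.

Fallback: separate oxidation from ring closure. Setting out from 36, Ag2O in CH2Cl2–MeOH at 0 °C should let the solvent trap each quinone methide as its benzylic methyl ether, giving the tris(C2-methoxy) hexaphenol F1, which can be purified away from the oxidant. Mild acid (camphorsulfonic acid, CH2Cl2, −20 °C) should then ionise the three para-hydroxybenzylic ethers and let the ring A phenols close under thermodynamic control. This is the way 1,3-diarylpropan-2-ol derivatives with a benzylic leaving group are cyclised to 2,3-trans-flavan-3-ols. The route is rejoined at 38.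

Step 14. The risk is poor or reversed facial selectivity in the hydride addition to the ortho-quinone methide: steric approach anti to the CH2-aryl arm would compete with the Felkin–Anh-type approach anti to C3–OBn. A second risk is enolisation of ketone 20 by the dianion. The diastereomers at this stage are small molecules and should be separable. Fallback: reverse the order in which hydride and aryl arrive at C4, which inverts the outcome for a given facial bias. Setting out from 8, reduction with LiAlH4 at −78 °C should give (2R)-3-[4-(allyloxy)-3-(benzyloxy)phenyl]-2-(benzyloxy)propanal F2. Addition of 21 gives the ortho-hydroxybenzylic alcohol F3. Iodine–magnesium exchange of 13 with i-PrMgCl gives [4-(allyloxy)-2-(benzyloxy)-5-bromophenyl]magnesium chloride F4. Warming the magnesium salt of F3 with excess F4 should generate the ortho-quinone methide F5, which takes up the aryl group 1,4 (the known arylation of ortho-quinone methides generated from ortho-hydroxybenzyl alcohols with Grignard reagents). The route is rejoined at 24.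

Step 20. Three processes can fail in one flask:
- incomplete loss of hydroxide from two crowded carbinols;
- face selectivity at two centres at once, where diastereomers would be hard to separate on a compound of this size;
- side reactions of the quinone methides with the free phenols.

Fallback: reduce before unmasking, by a cationic pathway. Setting out from 33, Et3SiH/CF3CO2H in CH2Cl2 at −40 °C (ionic hydrogenation of diaryl carbinols, to which allyl ethers are inert) should give the hexa-O-allyl tetradeca-O-benzyl tetramer F6. Its facial preference is that of a diaryl cation and need not be that of the neutral quinone methide. Pd(PPh3)4/NaBH4 in THF then removes the six allyl groups. The route is rejoined at 36.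

Step 17. The risk is enolisation of the α-benzyloxy ketone 27 or simple failure of a 2,6-dialkoxyaryl nucleophile to reach a hindered, branched ketone, which would return starting materials. Fallback: build the same carbinol with the roles exchanged. Setting out from 18, the lithium reagent 28 is acylated with the unhindered, non-enolisable amide 8 to give the 6-acyl-8-bromocatechin ketone F7. The less hindered aryllithium 26 (from 25) is then added to F7. The route is rejoined at 29.

Step 19. The risk is a failed or proton-quenched bromine–lithium exchange on a large substrate that carries a tertiary alkoxide and four allyl ethers, followed by a crowded addition at C8. Fallback: change the order of assembly so that unit 4 is attached while the catechin block is still small.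
- Setting out from 16, NIS gives 8-iodo-penta-O-benzylcatechin F8, and NBS then gives 6-bromo-8-iodo-penta-O-benzylcatechin F9.
- Iodine–lithium exchange gives the 8-lithio compound F10, which adds to 31 to give the C8 carbinol F11.
- Two equivalents of n-BuLi give the C6-lithiated alkoxide F12, which adds to ketone 27.
- The route is rejoined at 33.

## Further compounds

F1 | step 21 | tris(C2-methoxy) derivative of 36 (methoxy on C2 of units 1, 2 and 4; C2 epimers) | Oc1ccc(cc1OCc5ccccc5)C(OC)[C@@H](OCc5ccccc5)[C@@H](c1ccc(OCc5ccccc5)cc1O)c1c(OCc5ccccc5)cc(O)c(c1)[C@H]([C@H](OCc5ccccc5)C(OC)c1ccc(O)c(OCc5ccccc5)c1)c1c(OCc5ccccc5)c2c(c([C@H](c3ccc(OCc5ccccc5)cc3O)[C@H](OCc5ccccc5)C(OC)c3ccc(O)c(OCc5ccccc5)c3)c1OCc5ccccc5)O[C@H](c1ccc(OCc5ccccc5)c(OCc5ccccc5)c1)[C@@H](OCc5ccccc5)C2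
F2 | step 14 | (2R)-3-[4-(allyloxy)-3-(benzyloxy)phenyl]-2-(benzyloxy)propanal | O=C[C@H](OCc1ccccc1)Cc1ccc(OCC=C)c(OCc2ccccc2)c1
F3 | step 14 | 2-[(2R)-3-[4-(allyloxy)-3-(benzyloxy)phenyl]-2-(benzyloxy)-1-hydroxypropyl]-5-(benzyloxy)phenol (C1 epimers) | OC(c1ccc(OCc2ccccc2)cc1O)[C@H](OCc1ccccc1)Cc1ccc(OCC=C)c(OCc2ccccc2)c1
F4 | step 14 | [4-(allyloxy)-2-(benzyloxy)-5-bromophenyl]magnesium chloride | C=CCOc1cc(OCc2ccccc2)c([Mg]Cl)cc1Br
F5 | step 14 | 6-[(2R)-3-[4-(allyloxy)-3-(benzyloxy)phenyl]-2-(benzyloxy)propylidene]-3-(benzyloxy)cyclohexa-2,4-dien-1-one | O=C1C=C(OCc2ccccc2)C=CC1=C[C@H](OCc1ccccc1)Cc1ccc(OCC=C)c(OCc2ccccc2)c1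
F6 | step 20 | hexa-O-allyl tetradeca-O-benzyl open-chain tetramer (36 with its six phenols allylated) | C=CCOc1ccc(cc1OCc5ccccc5)C[C@@H](OCc5ccccc5)[C@@H](c1ccc(OCc5ccccc5)cc1OCC=C)c1c(OCc5ccccc5)cc(OCC=C)c(c1)[C@H]([C@H](OCc5ccccc5)Cc1ccc(OCC=C)c(OCc5ccccc5)c1)c1c(OCc5ccccc5)c2c(c([C@H](c3ccc(OCc5ccccc5)cc3OCC=C)[C@H](OCc5ccccc5)Cc3ccc(OCC=C)c(OCc5ccccc5)c3)c1OCc5ccccc5)O[C@H](c1ccc(OCc5ccccc5)c(OCc5ccccc5)c1)[C@@H](OCc5ccccc5)C2
F7 | step 17 | 8-bromo-6-[(2R)-3-[4-(allyloxy)-3-(benzyloxy)phenyl]-2-(benzyloxy)propanoyl]-penta-O-benzylcatechin | O=C([C@H](OCc5ccccc5)Cc1ccc(OCC=C)c(OCc5ccccc5)c1)c1c(OCc5ccccc5)c2c(c(Br)c1OCc5ccccc5)O[C@H](c1ccc(OCc5ccccc5)c(OCc5ccccc5)c1)[C@@H](OCc5ccccc5)C2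
F8 | step 19 | 8-iodo-3,5,7,3',4'-penta-O-benzylcatechin | c1ccccc1COc1cc(OCc3ccccc3)c2c(c1I)O[C@H](c1ccc(OCc3ccccc3)c(OCc3ccccc3)c1)[C@@H](OCc1ccccc1)C2
F9 | step 19 | 6-bromo-8-iodo-3,5,7,3',4'-penta-O-benzylcatechin | c1ccccc1COc1c(Br)c(OCc3ccccc3)c2c(c1I)O[C@H](c1ccc(OCc3ccccc3)c(OCc3ccccc3)c1)[C@@H](OCc1ccccc1)C2
F10 | step 19 | 6-bromo-8-lithio-3,5,7,3',4'-penta-O-benzylcatechin | c1ccccc1COc1c(Br)c(OCc3ccccc3)c2c(c1[Li])O[C@H](c1ccc(OCc3ccccc3)c(OCc3ccccc3)c1)[C@@H](OCc1ccccc1)C2
F11 | step 19 | 6-bromo-penta-O-benzylcatechin bearing at C8 the tertiary carbinol from addition to 31 (carbinol epimers) | Brc1c(OCc5ccccc5)c2c(c(C(O)(c3ccc(OCc5ccccc5)cc3OCC=C)[C@H](OCc5ccccc5)Cc3ccc(OCC=C)c(OCc5ccccc5)c3)c1OCc5ccccc5)O[C@H](c1ccc(OCc5ccccc5)c(OCc5ccccc5)c1)[C@@H](OCc5ccccc5)C2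
F12 | step 19 | lithium alkoxide of F11 with lithium in place of the C6 bromine | [Li]c1c(OCc5ccccc5)c2c(c(C(O[Li])(c3ccc(OCc5ccccc5)cc3OCC=C)[C@H](OCc5ccccc5)Cc3ccc(OCC=C)c(OCc5ccccc5)c3)c1OCc5ccccc5)O[C@H](c1ccc(OCc5ccccc5)c(OCc5ccccc5)c1)[C@@H](OCc5ccccc5)C2
A1 | alternative 1 | 6-bromo-7,3',4'-tri-O-benzylfisetinidol 3-acetate-(4α→6)-8-bromo-penta-O-benzylcatechin | Brc1cc2c(cc1OCc5ccccc5)O[C@H](c1ccc(OCc5ccccc5)c(OCc5ccccc5)c1)[C@@H](OC(C)=O)[C@@H]2c1c(OCc5ccccc5)c2c(c(Br)c1OCc5ccccc5)O[C@H](c1ccc(OCc5ccccc5)c(OCc5ccccc5)c1)[C@@H](OCc5ccccc5)C2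
A2 | alternative 1 | 8-bromo-penta-O-benzylcatechin bearing at C6 a 6-(benzyloxy)-5-bromo-2-[(3,4-dibenzyloxyphenyl)(mesyloxy)methyl]-2,3-dihydrobenzofuran-3-yl group | Brc1cc2c(cc1OCc5ccccc5)O[C@@H]([C@@H](OS(C)(=O)=O)c1ccc(OCc5ccccc5)c(OCc5ccccc5)c1)[C@@H]2c1c(OCc5ccccc5)c2c(c(Br)c1OCc5ccccc5)O[C@H](c1ccc(OCc5ccccc5)c(OCc5ccccc5)c1)[C@@H](OCc5ccccc5)C2
A3 | alternative 2 | perbenzylated fisetinidol-(4α→8)-catechin with benzyldimethylsilyl in place of the C3 hydroxyl of unit 4 | c1c(OCc5ccccc5)c2c(c([C@@H]3c4ccc(OCc5ccccc5)cc4O[C@H](c4ccc(OCc5ccccc5)c(OCc5ccccc5)c4)[C@H]3[Si](C)(C)Cc5ccccc5)c1OCc5ccccc5)O[C@H](c1ccc(OCc5ccccc5)c(OCc5ccccc5)c1)[C@@H](OCc5ccccc5)C2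
A4 | alternative 2 | 8-[[4-(benzyloxy)-2-hydroxyphenyl](hydroxy)methyl]-penta-O-benzylcatechin (carbinol epimers) | c1c(OCc5ccccc5)c2c(c(C(O)c3ccc(OCc5ccccc5)cc3O)c1OCc5ccccc5)O[C@H](c1ccc(OCc5ccccc5)c(OCc5ccccc5)c1)[C@@H](OCc5ccccc5)C2
A5 | alternative 2 | (E)-benzyl[2-(3,4-dibenzyloxyphenyl)ethenyl]dimethylsilane | C[Si](C)(Cc1ccccc1)/C=C/c1ccc(OCc2ccccc2)c(OCc2ccccc2)c1
A6 | alternative 3 | 7,3',4'-tri-O-benzylfisetinidol-(4α→8)-penta-O-benzylcatechin with a free C3 hydroxyl in unit 4 | c1c(OCc5ccccc5)c2c(c([C@@H]3c4ccc(OCc5ccccc5)cc4O[C@H](c4ccc(OCc5ccccc5)c(OCc5ccccc5)c4)[C@H]3O)c1OCc5ccccc5)O[C@H](c1ccc(OCc5ccccc5)c(OCc5ccccc5)c1)[C@@H](OCc5ccccc5)C2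
A7 | alternative 3 | 8-{[4-(benzyloxy)-2-[(1R)-1-(3,4-dibenzyloxyphenyl)-2-oxoethoxy]phenyl](trimethylsilyl)methyl}-penta-O-benzylcatechin (silane epimers) | c1c(OCc5ccccc5)c2c(c(C([Si](C)(C)C)c3ccc(OCc5ccccc5)cc3O[C@H](c3ccc(OCc5ccccc5)c(OCc5ccccc5)c3)C=O)c1OCc5ccccc5)O[C@H](c1ccc(OCc5ccccc5)c(OCc5ccccc5)c1)[C@@H](OCc5ccccc5)C2
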